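**Assumptions:** 5 and 14 are treated as purchased (each is otherwise one step from commodity chemicals); the enol-ether E/Z ratio in 11 is inconsequential. The route has not been run; selectivities are expectations from the cited reaction types.

## Retrosynthetic overview

1. Target 15 ⇒ bis-dihydrocoumarin 13 + 2 × keto-ester 14: both tetramethylcyclohexanetrione rings are closed last, together, by C-acylation/Dieckmann.
2. 13 ⇒ bis(allyl benzyl ether) 9 by enol-ether isomerisation, ozonolysis and lactonisation (two temporary lactone rings); the former carbinol carbon becomes C-1 of each trione.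
3. 9 ⇒ hexanoylphloroglucinol 5 by two rounds of Mitsunobu O-alkylation / aromatic Claisen [3,3] rearrangement; each Ar–CH(iPr) bond and stereocentre arises by 1,3-chirality transfer.
4. Allylic alcohol 4 ⇒ (R)-benzyl glycidyl ether 1 (the only purchased stereocentre) by ylide homologation and cross-metathesis.
5. Ring order: arene purchased → two lactone rings (temporary) → two trione rings.

## Route

**Step 1**
Reactants: 1, (R)-benzyl glycidyl ether
Product: 2, (2R)-1-(benzyloxy)but-3-en-2-ol
Conditions: Me3S⁺I⁻, n-BuLi, THF, –10 °C → rt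
Reagents that add atoms: trimethylsulfonium iodide, C[S+](C)C.[I-] (one CH2)
Why: Dimethylsulfonium methylide opens the epoxide at the terminal carbon and the β-alkoxy sulfonium salt eliminates Me2S (epoxide → one-carbon-homologated allylic alcohol); the C–O stereocentre is not touched.

**Step 2**
Reactants: 2; 3, 3-methylbut-1-ene (10 equiv)
Product: 4, (2R,3E)-1-(benzyloxy)-5-methylhex-3-en-2-ol
Conditions: Hoveyda–Grubbs II (3 mol %), CH2Cl2, 40 °C, sealed tube
Reagents that add atoms: none beyond reactant 3 (C=CC(C)C)
Why: Olefin cross-metathesis with an achiral Ru carbene and excess branched olefin gives the thermodynamic E-alkene (ethylene lost); the stereocentre is a spectator.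

**Step 3**
Reactants: 4; 5, 1-(2,4,6-trihydroxyphenyl)hexan-1-one (1.5 equiv)
Product: 6, 1-(4-{[(2S,3E)-1-(benzyloxy)-5-methylhex-3-en-2-yl]oxy}-2,6-dihydroxyphenyl)hexan-1-one
Conditions: PPh3, DIAD, THF, 0 °C → rt
Reagents that add atoms: none
Why: Mitsunobu etherification at the most acidic, non-chelated 4-OH proceeds by SN2 with inversion (R → S); the adjacent CH2OBn group disfavours ionisation and SN2′.

**Step 4**
Reactants: 6
Product: 7, 1-{3-[(3S,4E)-6-(benzyloxy)-2-methylhex-4-en-3-yl]-2,4,6-trihydroxyphenyl}hexan-1-one
Conditions: HMDS, PhNEt2, 180 °C, sealed tube; then 1 M HCl–MeOH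
Reagents that add atoms: none (transient TMS ethers are removed on work-up)
Why: Aromatic Claisen [3,3] rearrangement through a chair transition state with CH2OBn and iPr both pseudo-equatorial transfers chirality suprafacially from the C–O carbon to the new benzylic carbon; the two ortho positions are equivalent, and in-situ silylation of the liberated phenol suppresses abnormal-Claisen and cyclisation pathways.

**Step 5**
Reactants: 7; 4 (1.3 equiv)
Product: 8, 1-(4-{[(2S,3E)-1-(benzyloxy)-5-methylhex-3-en-2-yl]oxy}-3-[(3S,4E)-6-(benzyloxy)-2-methylhex-4-en-3-yl]-2,6-dihydroxyphenyl)hexan-1-one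
Conditions: PPh3, DIAD, toluene, 0 °C → rt
Reagents that add atoms: none
Why: A second Mitsunobu inversion at the non-chelated 4-OH; any 6-O-ether formed would rearrange to the same carbon in step 6.

**Step 6**
Reactants: 8
Product: 9, 1-{3,5-bis[(3S,4E)-6-(benzyloxy)-2-methylhex-4-en-3-yl]-2,4,6-trihydroxyphenyl}hexan-1-one
Conditions: HMDS, PhNEt2, 180 °C, sealed tube; then 1 M HCl–MeOH
Reagents that add atoms: none
Why: A second aromatic Claisen rearrangement to the only free ortho carbon, with the same chair/equatorial chirality transfer controlled by the ether stereocentre, sets the second benzylic centre in the same sense.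

**Step 7**
Reactants: 9
Product: 10, 2-hexanoyl-4,6-bis[(3S,4E)-6-(benzyloxy)-2-methylhex-4-en-3-yl]benzene-1,3,5-triyl triacetate
Conditions: Ac2O, pyridine, DMAP (cat.), CH2Cl2, rt
Reagents that add atoms: acetic anhydride, CC(=O)OC(C)=O
Why: Peracetylation deactivates the electron-rich ring towards ozone and chlorite in the next steps; room temperature avoids Kostanecki/Baker–Venkataraman chemistry of the o-acyloxy ketone.

**Step 8**
Reactants: 10
Product: 11, 2-hexanoyl-4,6-bis[(3R,5E)-6-(benzyloxy)-2-methylhex-5-en-3-yl]benzene-1,3,5-triyl triacetate (the descriptor changes only because CIP priorities change)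
Conditions: [Ir(cod)(PMePh2)2]PF6 (4 mol %, H2-activated, then N2), THF, rt
Reagents that add atoms: none
Why: Ir–H-mediated allyl ether → enol ether isomerisation moves each double bond one position away from the stereocentre into conjugation with oxygen; the hindered benzylic C–H is not engaged.

**Step 9**
Reactants: 11
Product: 12, 3,3'-[2,4,6-tris(acetyloxy)-5-hexanoyl-1,3-phenylene]bis[(3R)-4-methylpentanoic acid]
Conditions: O3, CH2Cl2, –78 °C; Me2S; then NaClO2, NaH2PO4, 2-methyl-2-butene, t-BuOH/H2O, 0 °C (one pot)
Reagents that add atoms: ozone, [O-][O+]=O; sodium chlorite, [Na+].[O-]Cl=O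
Why: Ozonolysis cleaves the electron-rich enol-ether C=C (benzyl formate lost) and Pinnick oxidation takes the aldehyde to the acid; the stereocentre is β to the carbonyl and cannot epimerise.

**Step 10**
Reactants: 12
Product: 13, (4R,10R)-6-hexanoyl-5-hydroxy-4,10-di(propan-2-yl)-3,4,9,10-tetrahydro-2H,8H-pyrano[2,3-f]chromene-2,8-dione
Conditions: K2CO3, MeOH, rt (Ar); HCl; then TsOH (cat.), PhMe, 80 °C
Reagents that add atoms: none
Why: Acetate methanolysis followed by acid-catalysed lactonisation of the o-hydroxy-hydrocinnamic acids gives two dihydrocoumarin rings, which activate both acyl groups as aryl esters; the regioisomeric lactone closed onto the other flanking OH converges in step 11.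

**Step 11**
Reactants: 13; 14, methyl 2,2,4-trimethyl-3-oxopentanoate (8 equiv)
Product: 15, myrtucommulone F, 1-{2,4,6-trihydroxy-3,5-bis[(1R)-1-(2-hydroxy-3,3,5,5-tetramethyl-4,6-dioxocyclohex-1-en-1-yl)-2-methylpropyl]phenyl}hexan-1-one
Conditions: KHMDS (7.5 equiv), THF, –78 °C → rt; 1 M HCl
Reagents that add atoms: none beyond reactant 14
Why: The tetrasubstituted potassium enolate of 14 is C-acylated by each aryl lactone (directly or via the E1cB ketene), and the resulting ketone enolate closes onto the methyl ester (Dieckmann), driven by formation of the β-triketone enolates; the stereocentres are not touched.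

## Compound list

1 | (R)-benzyl glycidyl ether | C1O[C@H]1COCc2ccccc2 | starting material
2 | (2R)-1-(benzyloxy)but-3-en-2-ol | O[C@@H](COCc1ccccc1)C=C | intermediate
3 | 3-methylbut-1-ene | C=CC(C)C | starting material
4 | (2R,3E)-1-(benzyloxy)-5-methylhex-3-en-2-ol | O[C@@H](COCc1ccccc1)/C=C/C(C)C | intermediate
5 | 1-(2,4,6-trihydroxyphenyl)hexan-1-one | CCCCCC(=O)c1c(O)cc(O)cc1O | starting material
6 | 4-O-[(2S,3E)-1-(benzyloxy)-5-methylhex-3-en-2-yl] ether of 5 | CCCCCC(=O)c1c(O)cc(O[C@H](COCc2ccccc2)/C=C/C(C)C)cc1O | intermediate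
7 | 3-[(3S,4E)-6-(benzyloxy)-2-methylhex-4-en-3-yl] derivative of 5 | CCCCCC(=O)c1c(O)cc(O)c([C@H](/C=C/COCc2ccccc2)C(C)C)c1O | intermediate
8 | 4-O-[(2S,3E)-allyl] ether of 7 | CCCCCC(=O)c1c(O)cc(O[C@H](COCc2ccccc2)/C=C/C(C)C)c([C@H](/C=C/COCc2ccccc2)C(C)C)c1O | intermediate
9 | 3,5-bis[(3S,4E)-6-(benzyloxy)-2-methylhex-4-en-3-yl] derivative of 5 | CCCCCC(=O)c1c(O)c([C@H](/C=C/COCc2ccccc2)C(C)C)c(O)c([C@H](/C=C/COCc2ccccc2)C(C)C)c1O | intermediate
10 | triacetate of 9 | CCCCCC(=O)c1c(OC(C)=O)c([C@H](/C=C/COCc2ccccc2)C(C)C)c(OC(C)=O)c([C@H](/C=C/COCc2ccccc2)C(C)C)c1OC(C)=O | intermediate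
11 | bis(benzyl enol ether) triacetate, (3R,5E) arms (E shown) | CCCCCC(=O)c1c(OC(C)=O)c([C@H](C/C=C/OCc2ccccc2)C(C)C)c(OC(C)=O)c([C@H](C/C=C/OCc2ccccc2)C(C)C)c1OC(C)=O | intermediate
12 | (3R,3'R)-diacid triacetate | CCCCCC(=O)c1c(OC(C)=O)c([C@H](CC(=O)O)C(C)C)c(OC(C)=O)c([C@H](CC(=O)O)C(C)C)c1OC(C)=O | intermediate
13 | (4R,10R)-bis-dihydrocoumarin, free OH chelated to the hexanoyl C=O | CCCCCC(=O)c1c(O)c2c(OC(=O)C[C@@H]2C(C)C)c3c1OC(=O)C[C@@H]3C(C)C | intermediate
14 | methyl 2,2,4-trimethyl-3-oxopentanoate | COC(=O)C(C)(C)C(=O)C(C)C | starting material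
15 | myrtucommulone F (R,R) | CCCCCC(=O)c1c(O)c([C@H](C2=C(O)C(C)(C)C(=O)C(C)(C)C2=O)C(C)C)c(O)c([C@H](C2=C(O)C(C)(C)C(=O)C(C)(C)C2=O)C(C)C)c1O | target

## Summary

Total steps: 11. Longest linear sequence: 11 (1 → 15; alcohol 4 is used twice).

Steps most likely to fail:

1. **Step 11** (double C-acylation/Dieckmann at two hindered arms). The enolate may O-acylate, or the non-enolisable diketone may undergo retro-Claisen cleavage. Fallback: stop step 9 at the dialdehyde, add the lithium enolate of 14 in an aldol reaction, oxidise the β-hydroxy ketones (DMP), close the rings with NaH, and remove the acetates last.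
2. **Steps 4 and 6** (Claisen at 180 °C on an ether whose aryloxide is a good leaving group). Ionisation or leakage through the chair with axial CH2OBn (Z-olefin, opposite configuration) would erode stereochemical purity and give the meso diastereomer. Fallback: run both Mitsunobu/Claisen cycles on 3,5-bis(benzyloxy)phenol, whose electron-rich ether rearranges at lower temperature, then introduce the hexanoyl group by Friedel–Crafts acylation at the single free ring carbon.
3. **Step 8** (isomerisation of hindered internal allyl ethers). It may be slow or migrate towards the benzylic carbon. Fallback: regioselective 9-BBN hydroboration–oxidation (boron at C-5, away from the branched benzylic carbon), hydrogenolysis of the benzyl ethers, NaIO4 cleavage of the 1,2-diols to the same dialdehyde, then Pinnick oxidation.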